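The numbers are made up.

In this flask monomer is conserved: D, G and Z.D together add up to the D charged, so knowing two gives the third.

D 3.0 M; Z 0.600 M; E 15 mM; time 15 min

    D + J → G + J, rate k1*[J]*[D] (k1 = 0.472 /M/s)
    Z + D → Z.D (k2 = 0.0245 /M/s)
    D + E → J + G (k3 = 0.0777 /M/s)
    G + J → D + J, rate k4*[J] as long as [G] is above zero (k4 = 0.744 /s)
    2 E → E2 (k5 = 0.364 /M/s)

- for a step with 2 of a species take k times the square, and two of it per event
- the average divides the monomer in chains by the number of chains begun, living and dead together
- run time (flask): 15 min

- average number of monomer units in a chain (chains begun, living or dead) at 15 min
- part of the D that has reacted at 15 min

We reckon by hand, link by link. Growth and unzipping both run on the living ends J, so D falls at the growth constant times J times its distance above a level set by the unzipping constant over the growth constant: 1.58 M, the floor of D, known as the equilibrium monomer concentration. The number of ends does not enter it. They set the time constant instead, the inverse of growth constant times J. Taking J as the E charged gives 2.35 min, so the run lasts 6.37 time constants and leaves a fraction 0.00171 of the gap.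

Z has a half-life of 0.16 min by its step alone, far shorter than the run, so we book its charge of 0.600 M as Z.D. The balance then puts 0.824 M in chains at full relaxation, or 0.822 M with the remaining gap. That makes 54.8 units per chain if each E starts one.

That last link is weak, since some E pairs off instead. Reaction with D removes E with time constant 0.0715 min, shorter than Z's half-life, so D stays near its charge meanwhile. Pairing goes with the square of E and reaction with D with E itself, so the ratio of the two losses is proportional to E, and we replace that falling ratio by its mean, taken at half the charge. The share lost is 2.34%, with an error of the order of its square, 0.0548%. That leaves 14.6 mM of chains. We commit to 56.1 units per chain and 47.4% reacted.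

The forecast says 56 and 47.4%, holding that “propagation and depropagation have essentially balanced”. Its chain length lies close to ours, and so does its part reacted.

The flask gives 56.2 units per chain and 47.4% reacted. At 15.0 min D stands at 1.58 M, level with the floor, and at 150 min the chains still average 56.3. A neighbour flask charged with 1.8 M of D has 1.20 M left once its Z is booked, less than the floor of 1.58 M. That neighbour ends at 15.0 min with D at 1.20 M, G at 0.0530% of its D charged, and 0.0662 units per chain.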